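The readings come from a simulation with constants of no real substance, noise included.

The closed, stirred vessel holds solid electrophile, which must dissolve before it can meet the nucleophile coming from the held gas. Each product formed also sends one acid into the buffer.

| flask | solid electrophile | buffer base | buffer acid | gas | remark | time |
|---|---|---|---|---|---|---|
| eta | 20 mM | 4 mM | 2 mM | 1.6 mM (held) | the very flask that is asked about, followed so far |  |
| flask | 20 mM | 4.00 mM | 2.00 mM | 1.6 mM (held) |  | 6.0 h |

- eta (time / h: solid electrophile / %, product / %): 0.417: 97.7, 1.6; 1.00: 98.4, 1.3; 2.00: 92.8, 4.4; 3.00: 87.3, 7.8

(each reading ± 1 percentage point)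

- acid is the free proton; pH is minus the decimal logarithm of its molar concentration
- solid, in amounts per volume of the solution: solid electrophile
- at the start none of nucleophile is dissolved
- the numbers in the tables scatter with a standard deviation of 1 percentage point
- reactions considered so far: electrophile + nucleophile -> acid + product + leaving group; protonated nucleophile <-> nucleophile + acid; buffer acid <-> buffer base + acid; gas <-> nucleophile; solid electrophile <-> electrophile
- at the start none of the solid electrophile is in solution
- what has only dissolved of solid electrophile counts as not reacted
- the earlier runs do not show the pH; that part of a forecast is a guess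

- part of the solid electrophile that has reacted (what has only dissolved counts as not reacted) at 6.0 h
- pH of the solution at 6.0 h

Look at the reading at 3.00 h: you have lost 12.7% of the solid but hold 7.8% of product. The two seem not to fit, yet the difference, 0.980 mM, can simply be dissolved electrophile, which counts as not reacted. The solid goes at a feed of 0.847 mM h⁻¹. Their ratio is 1.16 h: the hold-up time, dissolved electrophile over feed. It is rough, since it rests on readings that scatter by 1 percentage point.

If the gas keeps c(nucleophile) steady, electrophile is used in a pseudo-first-order way, so c(electrophile) rises until use matches feed. That rise has the hold-up time as its time constant, so it is unfinished after one of them; 3.00 h is 2.59 of them, which on this reckoning is about 92.5% of the way to balance. Near balance, product follows the solid lost, one hold-up time behind.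

For 6.0 h I reckon feed times (6.0 h less 1.16 h), which is 4.10 mM or 20.5% reacted. That much acid meets 4.00 mM of buffer base, and since the runs show no pH, any pH stays a guess.

The forecast says 20% and pH 7, “near neutral, with a wide range”. The flask gives 19.0% and pH 7.00.

    electrophile + nucleophile → acid + product + leaving group (k = 796 M⁻¹ h⁻¹)
    protonated nucleophile ⇌ nucleophile + acid, settled at all times (K = 7.90 × 10⁻⁷ M)
    buffer acid ⇌ buffer base + acid, settled at all times (K = 6.30 × 10⁻⁹ M)
    gas ⇌ nucleophile, rate k4*(csat - [nucleophile]) (kL = 2.19 h⁻¹)
    solid electrophile ⇌ electrophile, rate k5*(cs5 - [electrophile]) while solid is left; crystals form when [electrophile] > cs5 (solubility = 5.90 mM, k = 0.144 h⁻¹)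

At 2.55 h this flask makes electrophile 1.06 times as fast as it uses it, and at 6.00 h 1.03 times, while c(electrophile) goes from 3.54% at 3.00 h to 3.74% at 6.00 h, a quasi-steady state. Feed and the hold-up of 1.16 h give 5.68% for the same flask stopped at 2.5 h, and that flask stands at 6.25%.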